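**Retrosynthetic overview**

1. The target comes from its bis(methyl ether), 1-(3,4-dimethoxyphenyl)icosan-5-one, by O-demethylation. The aromatic ring is bought (methyl eugenol), so no ring is formed in the route.
2. The C5 carbonyl is made by C–O bond formation: hydration of the icosa-4,5-diene (allene) at its central carbon. Oxygen on the sp carbon gives the C5 ketone whichever C=C reacts, so the two near-identical alkyl arms need not be told apart (new Pd–OH method).
3. The allene comes from a one-pot allenation of hexadec-1-yne (C5–C20; its terminal carbon becomes C5) with 4-(3,4-dimethoxyphenyl)butanal (C1–C4), using morpholine and ZnI2.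
4. The aldehyde comes from linear hydroformylation of methyl eugenol, which adds C4.
5. There are no stereocentres. The transient allene axis is racemic and is erased by the hydration.

Assumption: the target has no stereocentre and no stereogenic double bond, so "single enantiomer" is read as the one achiral constitution drawn.

**Route**

Step 1
Reactants: 1 methyl eugenol (4-allyl-1,2-dimethoxybenzene)
Product: 2 4-(3,4-dimethoxyphenyl)butanal
Conditions: Rh(acac)(CO)2 (0.5 mol%), BiPhePhos (1 mol%), CO/H2 (1:1, 10 bar), PhMe, 80 °C
Reagents that add atoms: carbon monoxide ([C-]#[O+])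
Why: Linear-selective hydroformylation; the wide-bite-angle bisphosphite on rhodium steers hydride insertion so that the formyl group ends on the terminal alkene carbon, the aryl ethers are inert, and no stereocentre is formed.

Step 2
Reactants: 2 4-(3,4-dimethoxyphenyl)butanal, 3 hexadec-1-yne (1.2 equiv), 4 morpholine (1.4 equiv)
Product: 6 racemic 4-(icosa-4,5-dien-1-yl)-1,2-dimethoxybenzene, via propargylic amine 5 (not isolated)
Conditions: ZnI2 (0.8 equiv), PhMe, 130 °C, sealed tube
Reagents that add atoms: none
Why: Allenation of a terminal alkyne (Crabbé-type homologation): aldehyde–alkyne–amine coupling gives the propargylic amine, whose zinc-activated alkyne takes a hydride from the morpholine α-carbon (1,5-shift) with loss of the cyclic imine, so the former terminal alkyne carbon becomes the central allene carbon C5; the allene axis is formed racemic, which does not matter because step 3 destroys it.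

Step 3
Reactants: 6 racemic 4-(icosa-4,5-dien-1-yl)-1,2-dimethoxybenzene
Product: 7 1-(3,4-dimethoxyphenyl)icosan-5-one
Conditions: [(bpy)Pd(μ-OH)]2(OTf)2 (5 mol%), H2O (20 equiv), 1,4-dioxane, 60 °C, Ar
Reagents that add atoms: water (O)
Why: Proposed new method: redox-neutral hydration of an unactivated 1,3-dialkylallene at its central carbon by a hydroxo complex of divalent palladium; the allene inserts syn into the Pd–OH bond with oxygen going to the sp carbon, the same regiochemistry with which allenes insert into Pd–Cl and Pd–C bonds to give 2-substituted π-allyl complexes, the resulting 2-hydroxy-π-allyl complex is the enol tautomer of a palladium enolate and is protonated at carbon by water to release the ketone and regenerate Pd–OH, as in the enolate hydrolysis that closes conjugate additions catalysed by cationic bipyridine complexes of divalent palladium in water, and insertion into either C=C bond puts oxygen on C5, so the two alkyl arms need not be differentiated and no stereocentre results; the closest known reaction types are Wacker-type syn-hydroxypalladation and chloropalladation of allenes, whereas π-acids such as Ph3PAuNTf2 are known to deliver water to the terminal allene carbons instead.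

Step 4
Reactants: 7 1-(3,4-dimethoxyphenyl)icosan-5-one, 8 boron tribromide (3.5 equiv)
Product: 10 1-(3,4-dihydroxyphenyl)icosan-5-one, via cyclic bromoborane ester 9 (not isolated)
Conditions: CH2Cl2, −78 °C to 0 °C, 3 h; then H2O, 0 °C, work-up under N2
Reagents that add atoms: none
Why: Lewis acid-mediated aryl methyl ether cleavage (BBr3 demethylation): boron binds each methoxy oxygen and bromide removes the methyl group by SN2, the catechol is held as its boron ester until aqueous work-up, the ketone is only reversibly complexed, and no stereocentre is involved.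

**Compound list**

1 | methyl eugenol (4-allyl-1,2-dimethoxybenzene) | C=CCc1ccc(OC)c(OC)c1 | starting material
2 | 4-(3,4-dimethoxyphenyl)butanal | O=CCCCc1ccc(OC)c(OC)c1 | intermediate
3 | hexadec-1-yne | CCCCCCCCCCCCCCC#C | starting material
4 | morpholine | C1COCCN1 | starting material
5 | 4-[1-(3,4-dimethoxyphenyl)icos-5-yn-4-yl]morpholine (racemic, not isolated) | CCCCCCCCCCCCCCC#CC(N1CCOCC1)CCCc1ccc(OC)c(OC)c1 | intermediate
6 | 4-(icosa-4,5-dien-1-yl)-1,2-dimethoxybenzene (racemic allene) | CCCCCCCCCCCCCCC=C=CCCCc1ccc(OC)c(OC)c1 | intermediate
7 | 1-(3,4-dimethoxyphenyl)icosan-5-one | CCCCCCCCCCCCCCCC(=O)CCCCc1ccc(OC)c(OC)c1 | intermediate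
8 | boron tribromide | BrB(Br)Br | starting material
9 | 1-(2-bromo-1,3,2-benzodioxaborol-5-yl)icosan-5-one (not isolated) | CCCCCCCCCCCCCCCC(=O)CCCCc1ccc2OB(Br)Oc2c1 | intermediate
10 | 1-(3,4-dihydroxyphenyl)icosan-5-one (achiral) | CCCCCCCCCCCCCCCC(=O)CCCCc1ccc(O)c(O)c1 | target

**Step count and risks**

Total step count: 4. Longest linear sequence: 4 steps (1 → 2 → 6 → 7 → 10); hexadec-1-yne 3 enters at step 2.

The three steps most likely to fail:

Step 3 (the proposed hydration). Three things could go wrong:
- outer-sphere attack of water at C4 or C6, giving allylic alcohols;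
- attack of the electron-rich dimethoxyphenyl ring on the palladium-bound allene, closing a six-membered ring;
- β-hydride elimination from the palladium enolate, giving an enone and zerovalent palladium.

The fallback uses known chemistry, sets out from allene 6 and comes back at ketone 7. Copper–boryl addition with protonation (B2pin2, MeOH, (IPr)CuCl 5 mol%, NaOtBu 10 mol%, THF, rt) puts boron on the central allene carbon. It gives a mixture of (Z)-2-[1-(3,4-dimethoxyphenyl)icos-5-en-5-yl]-4,4,5,5-tetramethyl-1,3,2-dioxaborolane F5 and (Z)-2-[1-(3,4-dimethoxyphenyl)icos-4-en-5-yl]-4,4,5,5-tetramethyl-1,3,2-dioxaborolane F6, which differ only in the side on which the double bond lies. Oxidation of the unseparated mixture with NaBO3·4H2O in THF/H2O at rt turns the C–B bond of both into the C5 enol and hence into ketone 7.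

Step 2 (allenation). Both partners are linear and enolisable, so the aldehyde may condense with itself through its morpholine enamine, and the hydride shift may stall at propargylic amine 5. The fallback sets out from aldehyde 2 and alkyne 3 and comes back at allene 6. Alkyne 3 is deprotonated with n-BuLi (THF, −78 °C) and added to 2 to give racemic 1-(3,4-dimethoxyphenyl)icos-5-yn-4-ol F2. A Myers allene synthesis follows (2-nitrobenzenesulfonylhydrazide, PPh3, DEAD, THF, −15 °C to rt). The Mitsunobu reaction gives N-[1-(3,4-dimethoxyphenyl)icos-5-yn-4-yl]-2-nitrobenzenesulfonohydrazide F3, which loses the sulfinic acid to give [1-(3,4-dimethoxyphenyl)icos-5-yn-4-yl]diazene F4. This expels dinitrogen by retro-ene reaction with hydrogen delivery to C6, giving allene 6.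

Step 1 (hydroformylation). Some branched aldehyde and some isomerisation to the propenyl arene are possible, and pressure equipment is needed. The fallback sets out from methyl eugenol 1 and comes back at aldehyde 2. Cross-metathesis with acrolein (3 equiv) using the second-generation Hoveyda–Grubbs catalyst, (H2IMes)Cl2Ru(=CH-C6H4-2-OiPr) (2 mol%), in CH2Cl2 at 40 °C gives (E)-4-(3,4-dimethoxyphenyl)but-2-enal F1. Hydrogenation of its C=C bond only (H2 1 atm, Pd/C, EtOAc, rt) gives aldehyde 2.

**Further compounds**

F1 | step 1 | (E)-4-(3,4-dimethoxyphenyl)but-2-enal | O=C/C=C/Cc1ccc(OC)c(OC)c1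
F2 | step 2 | 1-(3,4-dimethoxyphenyl)icos-5-yn-4-ol (racemic) | CCCCCCCCCCCCCCC#CC(O)CCCc1ccc(OC)c(OC)c1
F3 | step 2 | N-[1-(3,4-dimethoxyphenyl)icos-5-yn-4-yl]-2-nitrobenzenesulfonohydrazide (racemic) | CCCCCCCCCCCCCCC#CC(CCCc1ccc(OC)c(OC)c1)N(N)S(=O)(=O)c1ccccc1[N+](=O)[O-]
F4 | step 2 | [1-(3,4-dimethoxyphenyl)icos-5-yn-4-yl]diazene (racemic) | CCCCCCCCCCCCCCC#CC(CCCc1ccc(OC)c(OC)c1)N=N
F5 | step 3 | (Z)-2-[1-(3,4-dimethoxyphenyl)icos-5-en-5-yl]-4,4,5,5-tetramethyl-1,3,2-dioxaborolane | CCCCCCCCCCCCCC/C=C(\CCCCc1ccc(OC)c(OC)c1)B1OC(C)(C)C(C)(C)O1
F6 | step 3 | (Z)-2-[1-(3,4-dimethoxyphenyl)icos-4-en-5-yl]-4,4,5,5-tetramethyl-1,3,2-dioxaborolane | CCCCCCCCCCCCCCC/C(B1OC(C)(C)C(C)(C)O1)=C\CCCc1ccc(OC)c(OC)c1
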